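The numbers in the tables are calculated on assumed constants, noise included.

Your vessel is stirred at constant volume, and every bis adduct in it has taken up partner twice. The question is what it costs to let one reagent in late.

| flask | starting material | partner | remark | time |
|---|---|---|---|---|
| green | 20 mM | 50 mM | run made earlier |  |
| amber | 10 mM | 50 mM | run made earlier |  |
| blue | 40 mM | 50 mM | run made earlier |  |
| Tuesday's | 20 mM (fed, over 2.0 h) | 50.0 mM | all else is in the flask from the start; the feed brings no volume worth counting | 5.0 h |
| Thursday's | 20 mM | 50.0 mM | everything together at the start | 5.0 h |
| Friday's | 20 mM (in portions, 2, over 2.0 h) | 50.0 mM | first portion at the start, last at 2.0 h | 5.0 h |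
| Sunday's | 20 mM | 50.0 mM (fed, over 2.0 h) | all else is in the flask from the start; the feed brings no volume worth counting | 5.0 h |

| run | time / h | bis adduct / % |
|---|---|---|
| green | 0.250 | 0 |
| green | 0.500 | 9 |
| green | 1.33 | 29 |
| green | 3.00 | 57 |
| amber | 0.333 | 6 |
| amber | 0.667 | 14 |
| amber | 1.50 | 36 |
| amber | 4.00 | 68 |
| blue | 0.500 | 8 |
| blue | 1.33 | 19 |
| blue | 2.50 | 35 |
| blue | 4.00 | 43 |

(readings scatter by 2 percentage points)

1. the flask that comes out highest in amount of bis adduct, in percent of the starting material charged, or "all alike" when all lie within 1.5 percentage points (Tuesday's / Thursday's / Friday's / Sunday's / all alike)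
2. bis adduct at the end, in percent of the starting material charged, Tuesday's
3. bis adduct at the end, in percent of the starting material charged, Thursday's
4. bis adduct at the end, in percent of the starting material charged, Friday's
5. bis adduct at the end, in percent of the starting material charged, Sunday's

- a species is counted by the starting material in it: one side product counts as two
- amounts and yields of bis adduct count crystals too
- given per volume of solution although it is solid: crystals
- the numbers in the tables scatter by 2 percentage points (one standard deviation)
- reactions considered so far: starting material + partner -> single product; partner + single product -> bis adduct; partner + bis adduct -> triple product; crystals <-> bis adduct; starting material <-> dormant form; starting material + single product -> side product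

Green holds twice amber's starting material, yet reads 29% at 1.33 h where amber reads 36% at 1.50 h. That is close, given the later reading and a scatter of 2 percentage points, so with partner in excess each bit of starting material seems to keep its own clock. Blue is the warning: it needs 0.0800 M of partner and holds 50 mM, less, so partner is its limiting reagent.

A steady feed over 2.0 h and portions at its two ends both bring the charge in, on average, 1.00 h after the start; call that the lateness. Tuesday's and Friday's should then read at 5.0 h like green at 4.00 h, and Thursday's like green at 5.0 h.

But green stops at 3.00 h. Its unreacted share falls at 0.300 h⁻¹ over its last stretch, and carried on, that gives 68.1% and 76.4%.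

The objection is that this pace needs partner. Counting two per bis adduct, green's partner averages 32.8 mM over that stretch and stands at 27.2 mM at its last reading, which is less. Scaled down, the pace is 0.249 h⁻¹, so I reckon 73.9% for Thursday's and 66.5% for the other two. Both still run high, since partner keeps falling, so I trust the gap of 7.4 points more than the levels.

A lean feed may spare some side product, so I hold the gap as an estimate. Sunday's partner comes in just as late, and blue shows what lean partner does, so I expect Sunday's below Tuesday's and Friday's, with Thursday's on top.

The forecast gave 73% for Tuesday's, 70% for Thursday's, 71% for Friday's and 60% for Sunday's, with Tuesday's highest, since feeding “trims side product but delays the slow step”; that parts from my order.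

The flasks give 66.4% for Thursday's, the highest, then 60.0% for Tuesday's, 58.8% for Friday's and 55.6% for Sunday's.

    starting material + partner → single product (k = 18.1 L mol⁻¹ h⁻¹)
    partner + single product → bis adduct (k = 22.8 L mol⁻¹ h⁻¹)
    partner + bis adduct → triple product (k = 0.520 L mol⁻¹ h⁻¹)
    crystals ⇌ bis adduct, rate k4*(cs4 - [bis adduct]) while solid is left; crystals form when [bis adduct] > cs4 (solubility = 0.560 mM, k = 2.78 h⁻¹)
    starting material ⇌ dormant form (K = 0.960, k = 0.218 h⁻¹)
    starting material + single product → side product (k = 3.54 L mol⁻¹ h⁻¹)

Thursday's stands 6.4 points above Tuesday's, and 7.5 points below my level; at 5.00 h Thursday's still holds 10.6% as single product. Friday's puts the lateness to use once more: its portions have aged 5.0 h and 3.00 h, so Thursday's end and green's 57% at 3.00 h average 61.7%, and Friday's gives 58.8%.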